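The target is read as a 2-benzylindan-1-one whose C1–C2 bond has been cut: the ester carbon on ring A C1 and the side-chain ketone carbon are separated only by C1, C2 and the benzylic CH2 of ring A, so reconnecting them gives a five-membered ring. That temporary bond comes from Meldrum's acid; the key step then closes the ring in one operation by intramolecular Friedel–Crafts acylation, joining ring A C1 to the future ester carbon with loss of acetone and CO2. The precursor is a 5,5-dibenzyl Meldrum's acid carrying both arenes, phenols masked as triisopropylsilyl ethers; only ring A has a free position ortho to its benzylic carbon. α-Hydroxylation and Pb(OAc)4/MeOH cleavage later reopen the ring.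

Key step: step 9

Remark on the chemistry: both phenols are carried as triisopropylsilyl (TIPS) ethers, because an ortho O-alkyl group that can leave as a cation (isopropyl, benzyl) is expected to be lost under the Lewis acid of the key step, after which the phenol would lactonise with the Meldrum's acid, and because its final removal with a boron halide would invite cyclodehydration of the o-hydroxybenzyl ketone to a benzofuran; aryl TIPS ethers are expected to survive metal-triflate catalysis and come off with buffered fluoride. The target has no stereocentre; C2 of the indanone intermediates is racemic.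

Step 1
Reactants: 1 2-chloro-1,3-dimethoxybenzene
Product: 3 4-chloro-3,5-dimethoxyphenol, via aryl pinacol boronate 2 (not isolated)
Conditions: [Ir(OMe)(cod)]2 (1.5 mol%), 4,4'-di-tert-butyl-2,2'-bipyridine (3 mol%), B2pin2 (1.0 equiv), THF, 80 °C; then KHSO5 (Oxone, 2KHSO5·KHSO4·K2SO4), acetone/H2O, rt
Reagents that add atoms: bis(pinacolato)diboron, CC1(C)OB(OC1(C)C)B1OC(C)(C)C(C)(C)O1 (boron of 2 only); potassium peroxymonosulfate, [K+].[O-]S(=O)(=O)OO (oxygen of 3)
Why: Iridium-catalysed C–H borylation is governed by sterics and should take place only at C5, the one C–H with no ortho substituent, and oxidation of the C–B bond in the same flask (one-pot borylation/oxidation) then gives the phenol.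

Step 2
Reactants: 3 4-chloro-3,5-dimethoxyphenol
Product: 5 3-chloro-6-hydroxy-2,4-dimethoxybenzaldehyde, via salicyl alcohol 4 (not isolated)
Conditions: MgCl2, Et3N, (CH2O)n, MeCN, reflux; aq. HCl work-up
Reagents that add atoms: formaldehyde (from paraformaldehyde), C=O
Why: Magnesium-mediated ortho-formylation of a phenol (Casnati–Skattebøl reaction): the magnesium phenoxide directs formaldehyde to an ortho carbon (both are equivalent here and the para carbon carries chlorine), and the salicyl alcohol so formed is oxidised by a second formaldehyde in an Oppenauer-type hydride transfer.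

Step 3
Reactants: 5 3-chloro-6-hydroxy-2,4-dimethoxybenzaldehyde
Product: 6 3-chloro-2,4-dimethoxy-6-[(triisopropylsilyl)oxy]benzaldehyde
Conditions: TIPSCl, imidazole, DMF, rt
Reagents that add atoms: triisopropylsilyl chloride, CC(C)[Si](Cl)(C(C)C)C(C)C
Why: Silylation of a phenol with a silyl chloride and imidazole; the bulky TIPS group is chosen because it survives base, mild acid and metal triflates.

Step 4
Reactants: 6 3-chloro-2,4-dimethoxy-6-[(triisopropylsilyl)oxy]benzaldehyde; 7 Meldrum's acid (2,2-dimethyl-1,3-dioxane-4,6-dione)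
Product: 9 5-{3-chloro-2,4-dimethoxy-6-[(triisopropylsilyl)oxy]benzyl}-2,2-dimethyl-1,3-dioxane-4,6-dione, via alkylidene Meldrum's acid 8 (not isolated)
Conditions: L-proline (20 mol%), Hantzsch ester (1.05 equiv), EtOH, rt
Reagents that add atoms: none
Why: Three-component reductive alkylation: proline-catalysed Knoevenagel condensation gives the alkylidene Meldrum's acid, which is reduced at once by conjugate hydride transfer from the Hantzsch ester, so that monoalkylation is the only outcome.

Step 5
Reactants: 10 2-hydroxy-4-methylbenzaldehyde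
Product: 11 4-methyl-2-[(triisopropylsilyl)oxy]benzaldehyde
Conditions: TIPSCl, imidazole, DMF, rt
Reagents that add atoms: triisopropylsilyl chloride, CC(C)[Si](Cl)(C(C)C)C(C)C
Why: Silylation of a phenol with a silyl chloride and imidazole, giving the same acid-tolerant, fluoride-labile protection as on ring B.

Step 6
Reactants: 11 4-methyl-2-[(triisopropylsilyl)oxy]benzaldehyde
Product: 12 {4-methyl-2-[(triisopropylsilyl)oxy]phenyl}methanol
Conditions: NaBH4, MeOH/THF, 0 °C
Reagents that add atoms: none
Why: Hydride reduction of an aromatic aldehyde to the benzylic alcohol, run cold and quenched early so that the silyl group stays on the phenol oxygen.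

Step 7
Reactants: 12 {4-methyl-2-[(triisopropylsilyl)oxy]phenyl}methanol
Product: 13 1-(bromomethyl)-4-methyl-2-[(triisopropylsilyl)oxy]benzene
Conditions: CBr4, PPh3, CH2Cl2, 0 °C; used without delay
Reagents that add atoms: carbon tetrabromide, BrC(Br)(Br)Br
Why: Appel reaction, which converts the benzylic alcohol into the bromide under neutral conditions that leave the aryl silyl ether intact.

Step 8
Reactants: 9 5-{3-chloro-2,4-dimethoxy-6-[(triisopropylsilyl)oxy]benzyl}-2,2-dimethyl-1,3-dioxane-4,6-dione; 13 1-(bromomethyl)-4-methyl-2-[(triisopropylsilyl)oxy]benzene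
Product: 14 5-{3-chloro-2,4-dimethoxy-6-[(triisopropylsilyl)oxy]benzyl}-2,2-dimethyl-5-{4-methyl-2-[(triisopropylsilyl)oxy]benzyl}-1,3-dioxane-4,6-dione
Conditions: K2CO3, dry MeCN, rt
Reagents that add atoms: none
Why: SN2 C-alkylation of the stabilised, soft anion of a 5-monosubstituted Meldrum's acid by a reactive benzylic bromide, which builds the quaternary carbon carrying both arenes.

Step 9
Reactants: 14 5-{3-chloro-2,4-dimethoxy-6-[(triisopropylsilyl)oxy]benzyl}-2,2-dimethyl-5-{4-methyl-2-[(triisopropylsilyl)oxy]benzyl}-1,3-dioxane-4,6-dione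
Product: 16 racemic 2-{3-chloro-2,4-dimethoxy-6-[(triisopropylsilyl)oxy]benzyl}-6-methyl-4-[(triisopropylsilyl)oxy]indan-1-one, via indanone-2-carboxylic acid 15 (not isolated)
Conditions: Sc(OTf)3 (10 mol%), MeNO2 (0.05 M), 100 °C
Reagents that add atoms: none
Why: Sc(OTf)3 binds a Meldrum's acid carbonyl, ring A attacks it in an electrophilic aromatic substitution through its C–H ortho to the benzylic carbon, and the ring-opened adduct loses acetone and then CO2 (through β-keto acid 15) to give the 2-substituted indanone. The closest known reaction type is the metal-triflate-catalysed intramolecular Friedel–Crafts acylation of 5,5-disubstituted benzyl Meldrum's acids to 1-indanones, which is expected to work on benzyl groups lacking activating substituents and in the presence of aryl silyl ethers. The five-membered ring closes in a 5-exo-trig manner at the acyl carbon, the tether being the benzylic CH2 and the quaternary carbon. The only new stereocentre, C2 of the indanone, arises on decarboxylation without control, is racemic, and is erased in step 11. Site selectivity between the two arenes is needed and is secured by substitution: ring A has one unsubstituted carbon next to its CH2-bearing carbon, whereas ring B, although the more nucleophilic arene, carries oxygen on both such carbons and offers no site for a five-membered closure, and its single C–H is shielded by the flanking OTIPS and OMe groups against intermolecular acylation at this dilution. The bulky silyl groups should also keep the ortho oxygens from attacking the acyl donor, which is the main competing pathway.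

Step 10
Reactants: 16 racemic 2-{3-chloro-2,4-dimethoxy-6-[(triisopropylsilyl)oxy]benzyl}-6-methyl-4-[(triisopropylsilyl)oxy]indan-1-one
Product: 18 racemic 2-{3-chloro-2,4-dimethoxy-6-[(triisopropylsilyl)oxy]benzyl}-2-hydroxy-6-methyl-4-[(triisopropylsilyl)oxy]indan-1-one, via potassium enolate 17 (not isolated)
Conditions: KN(SiMe3)2, THF, −78 °C; then 3-phenyl-2-(phenylsulfonyl)oxaziridine, −78 °C; aq. NH4Cl
Reagents that add atoms: 3-phenyl-2-(phenylsulfonyl)oxaziridine (Davis oxaziridine), O=S(=O)(c1ccccc1)N1OC1c1ccccc1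
Why: Enolate oxidation with a Davis oxaziridine: C2 is the only enolisable carbon, its potassium enolate attacks the oxaziridine oxygen, and the tertiary carbinol centre forms as a racemate that is destroyed in step 11.

Step 11
Reactants: 18 racemic 2-{3-chloro-2,4-dimethoxy-6-[(triisopropylsilyl)oxy]benzyl}-2-hydroxy-6-methyl-4-[(triisopropylsilyl)oxy]indan-1-one
Product: 19 methyl 2-(3-{3-chloro-2,4-dimethoxy-6-[(triisopropylsilyl)oxy]phenyl}-2-oxopropyl)-5-methyl-3-[(triisopropylsilyl)oxy]benzoate
Conditions: Pb(OAc)4 (1.1 equiv), MeOH/toluene 1:1, 0 °C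
Reagents that add atoms: methanol, CO
Why: Criegee-type cleavage of an α-ketol by Pb(OAc)4 in methanol: the methanol hemiketal of the ketone behaves as a 1,2-diol, and its fragmentation breaks the C1–C2 bond so that C1 leaves as the methyl ester on ring A and C2 as the ketone between the two benzylic CH2 groups.

Step 12
Reactants: 19 methyl 2-(3-{3-chloro-2,4-dimethoxy-6-[(triisopropylsilyl)oxy]phenyl}-2-oxopropyl)-5-methyl-3-[(triisopropylsilyl)oxy]benzoate
Product: 20 methyl 2-[3-(3-chloro-6-hydroxy-2,4-dimethoxyphenyl)-2-oxopropyl]-3-hydroxy-5-methylbenzoate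
Conditions: Bu4NF (2.4 equiv), AcOH (2.4 equiv), THF, 0 °C
Reagents that add atoms: none
Why: Fluoride-induced cleavage of both aryl silyl ethers; the acetic acid buffer keeps the phenols protonated, which should prevent phenoxide-driven condensation of the benzylic ketone with the ester as well as acid-driven cyclodehydration to a benzofuran.

Compound list
1 | 2-chloro-1,3-dimethoxybenzene | COc1cccc(OC)c1Cl | starting material
2 | 2-(4-chloro-3,5-dimethoxyphenyl)-4,4,5,5-tetramethyl-1,3,2-dioxaborolane (formed in the flask) | COc1cc(B2OC(C)(C)C(C)(C)O2)cc(OC)c1Cl | intermediate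
3 | 4-chloro-3,5-dimethoxyphenol | COc1cc(O)cc(OC)c1Cl | intermediate
4 | 4-chloro-2-(hydroxymethyl)-3,5-dimethoxyphenol (formed in the flask as its magnesium salt) | COc1cc(O)c(CO)c(OC)c1Cl | intermediate
5 | 3-chloro-6-hydroxy-2,4-dimethoxybenzaldehyde | COc1cc(O)c(C=O)c(OC)c1Cl | intermediate
6 | 3-chloro-2,4-dimethoxy-6-[(triisopropylsilyl)oxy]benzaldehyde | COc1cc(O[Si](C(C)C)(C(C)C)C(C)C)c(C=O)c(OC)c1Cl | intermediate
7 | Meldrum's acid (2,2-dimethyl-1,3-dioxane-4,6-dione) | CC1(C)OC(=O)CC(=O)O1 | starting material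
8 | 5-{3-chloro-2,4-dimethoxy-6-[(triisopropylsilyl)oxy]benzylidene}-2,2-dimethyl-1,3-dioxane-4,6-dione (formed in the flask) | COc1cc(O[Si](C(C)C)(C(C)C)C(C)C)c(C=C2C(=O)OC(C)(C)OC2=O)c(OC)c1Cl | intermediate
9 | 5-{3-chloro-2,4-dimethoxy-6-[(triisopropylsilyl)oxy]benzyl}-2,2-dimethyl-1,3-dioxane-4,6-dione | COc1cc(O[Si](C(C)C)(C(C)C)C(C)C)c(CC2C(=O)OC(C)(C)OC2=O)c(OC)c1Cl | intermediate
10 | 2-hydroxy-4-methylbenzaldehyde | Cc1ccc(C=O)c(O)c1 | starting material
11 | 4-methyl-2-[(triisopropylsilyl)oxy]benzaldehyde | Cc1ccc(C=O)c(O[Si](C(C)C)(C(C)C)C(C)C)c1 | intermediate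
12 | {4-methyl-2-[(triisopropylsilyl)oxy]phenyl}methanol | Cc1ccc(CO)c(O[Si](C(C)C)(C(C)C)C(C)C)c1 | intermediate
13 | 1-(bromomethyl)-4-methyl-2-[(triisopropylsilyl)oxy]benzene | Cc1ccc(CBr)c(O[Si](C(C)C)(C(C)C)C(C)C)c1 | intermediate
14 | 5-{3-chloro-2,4-dimethoxy-6-[(triisopropylsilyl)oxy]benzyl}-2,2-dimethyl-5-{4-methyl-2-[(triisopropylsilyl)oxy]benzyl}-1,3-dioxane-4,6-dione (achiral) | CC1(C)OC(=O)C(Cc2ccc(C)cc2O[Si](C(C)C)(C(C)C)C(C)C)(Cc2c(O[Si](C(C)C)(C(C)C)C(C)C)cc(OC)c(Cl)c2OC)C(=O)O1 | intermediate
15 | racemic 2-{3-chloro-2,4-dimethoxy-6-[(triisopropylsilyl)oxy]benzyl}-6-methyl-1-oxo-4-[(triisopropylsilyl)oxy]indane-2-carboxylic acid (formed in the flask) | OC(=O)C1(Cc2c(O[Si](C(C)C)(C(C)C)C(C)C)cc(OC)c(Cl)c2OC)Cc2c(O[Si](C(C)C)(C(C)C)C(C)C)cc(C)cc2C1=O | intermediate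
16 | racemic 2-{3-chloro-2,4-dimethoxy-6-[(triisopropylsilyl)oxy]benzyl}-6-methyl-4-[(triisopropylsilyl)oxy]indan-1-one | O=C1C(Cc2c(O[Si](C(C)C)(C(C)C)C(C)C)cc(OC)c(Cl)c2OC)Cc2c(O[Si](C(C)C)(C(C)C)C(C)C)cc(C)cc21 | intermediate
17 | potassium enolate of 16, potassium 2-{3-chloro-2,4-dimethoxy-6-[(triisopropylsilyl)oxy]benzyl}-5-methyl-7-[(triisopropylsilyl)oxy]-1H-inden-3-olate (formed in the flask) | [K+].[O-]C1=C(Cc2c(O[Si](C(C)C)(C(C)C)C(C)C)cc(OC)c(Cl)c2OC)Cc2c(O[Si](C(C)C)(C(C)C)C(C)C)cc(C)cc21 | intermediate
18 | racemic 2-{3-chloro-2,4-dimethoxy-6-[(triisopropylsilyl)oxy]benzyl}-2-hydroxy-6-methyl-4-[(triisopropylsilyl)oxy]indan-1-one | O=C1c2cc(C)cc(O[Si](C(C)C)(C(C)C)C(C)C)c2CC1(O)Cc1c(O[Si](C(C)C)(C(C)C)C(C)C)cc(OC)c(Cl)c1OC | intermediate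
19 | methyl 2-(3-{3-chloro-2,4-dimethoxy-6-[(triisopropylsilyl)oxy]phenyl}-2-oxopropyl)-5-methyl-3-[(triisopropylsilyl)oxy]benzoate | COC(=O)c1cc(C)cc(O[Si](C(C)C)(C(C)C)C(C)C)c1CC(=O)Cc1c(O[Si](C(C)C)(C(C)C)C(C)C)cc(OC)c(Cl)c1OC | intermediate
20 | methyl 2-[3-(3-chloro-6-hydroxy-2,4-dimethoxyphenyl)-2-oxopropyl]-3-hydroxy-5-methylbenzoate (no stereocentre) | COC(=O)c1cc(C)cc(O)c1CC(=O)Cc1c(O)cc(OC)c(Cl)c1OC | target

Total step count: 12 steps.
Longest linear sequence: 9 steps (steps 1, 2, 3, 4, 8, 9, 10, 11, 12); the ring A branch (steps 5–7) joins at step 8.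

Steps most likely to fail

Step 9 (key step). The ring A carbon to be acylated is activated only by its ortho alkyl group and lies meta to the silyloxy group, so ring closure may be slow. Loss of a silyl group followed by lactonisation of the freed phenol onto the Meldrum's acid, or intermolecular acylation of ring B, could then take over. The fallback forms the same bond with reversed polarity from an aryl metal (Parham-type cyclisation); it sets out from aldehyde 11 and Meldrum's acid 9 and comes back at indanone 16. Aldehyde 11 is converted in the flask into its α-amino alkoxide with LiN(Me)CH2CH2NMe2, lithiated with n-BuLi at the only free position ortho to the masked formyl group, and quenched with I2 to give 2-iodo-4-methyl-6-[(triisopropylsilyl)oxy]benzaldehyde F1. Reduction with NaBH4 gives {2-iodo-4-methyl-6-[(triisopropylsilyl)oxy]phenyl}methanol F2, and CBr4/PPh3 gives 2-(bromomethyl)-1-iodo-5-methyl-3-[(triisopropylsilyl)oxy]benzene F3. Alkylation of 9 with F3 (K2CO3, MeCN) gives 5-{3-chloro-2,4-dimethoxy-6-[(triisopropylsilyl)oxy]benzyl}-5-{2-iodo-4-methyl-6-[(triisopropylsilyl)oxy]benzyl}-2,2-dimethyl-1,3-dioxane-4,6-dione F4. Iodine–magnesium exchange with iPrMgCl·LiCl (THF, −40 °C) places an aryl Grignard reagent next to a Meldrum's acid carbonyl; five-membered ring closure, acidic work-up and gentle warming with loss of acetone and CO2 (through 15) should give 16.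

Step 4. Condensation of the doubly ortho-substituted, electron-rich aldehyde may be sluggish, and the push–pull alkylidene intermediate may shed its ortho silyl group and close to a coumarin-3-carboxylic acid before hydride transfer. The fallback reverses the roles of the two arenes; it sets out from aldehyde 11, Meldrum's acid 7 and aldehyde 6 and comes back at precursor 14, so that steps 6 to 8 are not needed. The same reductive alkylation is run on the less hindered ring A aldehyde 11 with 7, which should give 2,2-dimethyl-5-{4-methyl-2-[(triisopropylsilyl)oxy]benzyl}-1,3-dioxane-4,6-dione F5. Aldehyde 6 is only reduced (NaBH4, MeOH/THF, 0 °C) to {3-chloro-2,4-dimethoxy-6-[(triisopropylsilyl)oxy]phenyl}methanol F6. Mitsunobu C-alkylation of F5 with F6 (PPh3, DIAD, THF, 0 °C to rt) then forms the quaternary carbon of 14.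

Step 10. Oxygen transfer to the crowded, tetrasubstituted enolate may be slow or incomplete, and the enolate may instead add to the sulfonylimine by-product. The fallback cleaves the C1–C2 bond directly at the enol ether stage without passing through the ketol; it sets out from indanone 16 and comes back at keto ester 19, so that step 11 is not needed. Silylation of 16 (TMSCl, NaI, Et3N, MeCN) gives the silyl enol ether {[2-{3-chloro-2,4-dimethoxy-6-[(triisopropylsilyl)oxy]benzyl}-5-methyl-7-[(triisopropylsilyl)oxy]-1H-inden-3-yl]oxy}trimethylsilane F7. Ozonolysis (O3, CH2Cl2/MeOH, −78 °C, stopped at first excess; Me2S) and hydrolysis of the silyl ester on work-up should give 2-(3-{3-chloro-2,4-dimethoxy-6-[(triisopropylsilyl)oxy]phenyl}-2-oxopropyl)-5-methyl-3-[(triisopropylsilyl)oxy]benzoic acid F8. Esterification with Me3SiCHN2 (toluene/MeOH, 0 °C) gives 19.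

Further compounds
F1 | step 9 | 2-iodo-4-methyl-6-[(triisopropylsilyl)oxy]benzaldehyde | Cc1cc(I)c(C=O)c(O[Si](C(C)C)(C(C)C)C(C)C)c1
F2 | step 9 | {2-iodo-4-methyl-6-[(triisopropylsilyl)oxy]phenyl}methanol | Cc1cc(I)c(CO)c(O[Si](C(C)C)(C(C)C)C(C)C)c1
F3 | step 9 | 2-(bromomethyl)-1-iodo-5-methyl-3-[(triisopropylsilyl)oxy]benzene | Cc1cc(I)c(CBr)c(O[Si](C(C)C)(C(C)C)C(C)C)c1
F4 | step 9 | 5-{3-chloro-2,4-dimethoxy-6-[(triisopropylsilyl)oxy]benzyl}-5-{2-iodo-4-methyl-6-[(triisopropylsilyl)oxy]benzyl}-2,2-dimethyl-1,3-dioxane-4,6-dione | CC1(C)OC(=O)C(Cc2c(I)cc(C)cc2O[Si](C(C)C)(C(C)C)C(C)C)(Cc2c(O[Si](C(C)C)(C(C)C)C(C)C)cc(OC)c(Cl)c2OC)C(=O)O1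
F5 | step 4 | 2,2-dimethyl-5-{4-methyl-2-[(triisopropylsilyl)oxy]benzyl}-1,3-dioxane-4,6-dione | CC1(C)OC(=O)C(Cc2ccc(C)cc2O[Si](C(C)C)(C(C)C)C(C)C)C(=O)O1
F6 | step 4 | {3-chloro-2,4-dimethoxy-6-[(triisopropylsilyl)oxy]phenyl}methanol | COc1cc(O[Si](C(C)C)(C(C)C)C(C)C)c(CO)c(OC)c1Cl
F7 | step 10 | {[2-{3-chloro-2,4-dimethoxy-6-[(triisopropylsilyl)oxy]benzyl}-5-methyl-7-[(triisopropylsilyl)oxy]-1H-inden-3-yl]oxy}trimethylsilane | C[Si](C)(C)OC1=C(Cc2c(O[Si](C(C)C)(C(C)C)C(C)C)cc(OC)c(Cl)c2OC)Cc2c(O[Si](C(C)C)(C(C)C)C(C)C)cc(C)cc21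
F8 | step 10 | 2-(3-{3-chloro-2,4-dimethoxy-6-[(triisopropylsilyl)oxy]phenyl}-2-oxopropyl)-5-methyl-3-[(triisopropylsilyl)oxy]benzoic acid | OC(=O)c1cc(C)cc(O[Si](C(C)C)(C(C)C)C(C)C)c1CC(=O)Cc1c(O[Si](C(C)C)(C(C)C)C(C)C)cc(OC)c(Cl)c1OC
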